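The route rests on cutting the dimethylpyran ring away from ring B at its two aryl bonds, C4'–O and C5'–CH=. In one flask, a (Z)-alkenylboronate that carries the masked tertiary alkoxide is joined to a 5-bromo-4-fluoro-2-alkoxybenzaldehyde: Suzuki–Miyaura coupling at C5' is followed by intramolecular SNAr of the alkoxide at C4'. The step exploits that the pyran oxygen sits para to C1', which at the aldehyde level activates C4'–F, and it gives the linear 6,7-fused chromene that phenol/enal condensations miss. Claisen–Schmidt condensation with a 3-prenyl resacetophenone, a catalytic asymmetric oxa-Michael ring closure that sets C2 as S, and MOM removal finish the flavanone.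

Key step: step 3

Assumption: the quinidine-derived bifunctional thiourea is taken to deliver the (2S) series; should the sense of induction prove opposite, its quinine-derived pseudoenantiomer takes its place with no other change.

Step 1
Reactants: 1 5-bromo-4-fluoro-2-hydroxybenzaldehyde
Product: 2 5-bromo-4-fluoro-2-(methoxymethoxy)benzaldehyde
Conditions: MOMCl, K2CO3, acetone, 0 °C to rt
Reagents that add atoms: chloromethyl methyl ether, COCCl
Why: Williamson-type O-alkylation of the phenoxide; the MOM ether keeps the ring from becoming a deactivating phenoxide in the later SNAr and survives all basic steps.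

Step 2
Reactants: 3 trimethyl[(2-methylbut-3-yn-2-yl)oxy]silane
Product: 4 (Z)-trimethyl{[2-methyl-4-(4,4,5,5-tetramethyl-1,3,2-dioxaborolan-2-yl)but-3-en-2-yl]oxy}silane
Conditions: HBpin, [Rh(cod)Cl]2 (1.5 mol%), P(i-Pr)3 (6 mol%), Et3N, cyclohexane, rt (alkyne in slight excess)
Reagents that add atoms: pinacolborane, [H]B1OC(C)(C)C(C)(C)O1
Why: Rhodium-catalysed anti-Markovnikov trans-hydroboration of a terminal alkyne through a rhodium vinylidene places boron cis to the CMe2(OSiMe3) group and should give the Z alkenylboronate; the silyl ether keeps the tertiary alcohol away from the borane.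

Step 3
Reactants: 2 5-bromo-4-fluoro-2-(methoxymethoxy)benzaldehyde; 4 (Z)-alkenylboronate silyl ether
Product: 7 7-(methoxymethoxy)-2,2-dimethyl-2H-chromene-6-carbaldehyde, via Z-alkenyl fluoroarene silyl ether 5 (not isolated), via Z-alkenyl fluoroarene tertiary alkoxide 6 (not isolated)
Conditions: Pd(PPh3)4 (5 mol%), CsF (4 equiv), DMF, 70 then 100 °C
Reagents that add atoms: none
Why: Zerovalent palladium inserts into the C5–Br bond of 2 (C–F and the aldehyde stay untouched), and fluoride-assisted transmetalation of 4 with retention of the Z geometry followed by reductive elimination forms the aryl–CH= bond (5). Fluoride then cleaves the O–Si bond, and the cesium tertiary alkoxide 6, held cis to the arene by the Z alkene, attacks C4 and expels fluoride through a Meisenheimer complex stabilised by the para formyl group, which forms the aryl–O bond. The closest known reaction type is a Suzuki–Miyaura coupling run in tandem with an intramolecular SNAr etherification. The pyran ring closes in a formal 6-exo-trig addition–elimination at the aromatic carbon. No stereocenter is formed; the step needs retention of the Z alkene, which the stereoretentive transmetalation of the alkenylboronate secures, and the linear regiochemistry, which is fixed by the positions of Br and F in 2 and cannot drift to the angular isomer.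

Step 4
Reactants: 8 1-(2,4-dihydroxyphenyl)ethan-1-one; 9 1-bromo-3-methylbut-2-ene
Product: 10 1-[2,4-dihydroxy-3-(3-methylbut-2-en-1-yl)phenyl]ethan-1-one
Conditions: KOH (10% aq), 0 °C to rt
Reagents that add atoms: none
Why: C-alkylation of the ambident resorcinolate in water, where hydrogen bonding to oxygen favours attack through carbon, at C3, the position ortho to both oxygens.

Step 5
Reactants: 10 1-[2,4-dihydroxy-3-(3-methylbut-2-en-1-yl)phenyl]ethan-1-one
Product: 11 1-[2-hydroxy-4-(methoxymethoxy)-3-(3-methylbut-2-en-1-yl)phenyl]ethan-1-one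
Conditions: MOMCl (1.1 equiv), K2CO3, acetone, rt
Reagents that add atoms: chloromethyl methyl ether, COCCl
Why: Selective O-alkylation of the free 4-OH; the 2-OH is hydrogen-bonded to the ketone and stays free for the later ring closure.

Step 6
Reactants: 11 1-[2-hydroxy-4-(methoxymethoxy)-3-(3-methylbut-2-en-1-yl)phenyl]ethan-1-one; 7 7-(methoxymethoxy)-2,2-dimethyl-2H-chromene-6-carbaldehyde
Product: 12 (E)-1-[2-hydroxy-4-(methoxymethoxy)-3-(3-methylbut-2-en-1-yl)phenyl]-3-[7-(methoxymethoxy)-2,2-dimethyl-2H-chromen-6-yl]prop-2-en-1-one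
Conditions: KOH, EtOH/H2O, rt; then dilute acid to pH 5
Reagents that add atoms: none
Why: Claisen–Schmidt condensation of the methyl ketone enolate with the non-enolisable aldehyde; E1cB dehydration should give the E enone, and the chalcone phenoxide does not cyclise in strong base.

Step 7
Reactants: 12 2'-hydroxychalcone
Product: 13 (2S)-7-(methoxymethoxy)-2-[7-(methoxymethoxy)-2,2-dimethyl-2H-chromen-6-yl]-8-(3-methylbut-2-en-1-yl)-2,3-dihydro-4H-chromen-4-one
Conditions: thiourea from 9-amino-9-deoxy-epi-quinidine and 3,5-bis(trifluoromethyl)phenyl isothiocyanate (10 mol%), toluene, rt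
Reagents that add atoms: none
Why: Asymmetric intramolecular oxa-Michael addition (6-endo-trig) under bifunctional cinchona thiourea catalysis; the thiourea binds the enone carbonyl and the quinuclidine orients the phenol, so oxygen adds to one face of the β-carbon and should set C2 as S.

Step 8
Reactants: 13 bis-MOM (2S)-flavanone
Product: 14 (2S)-7-hydroxy-2-(7-hydroxy-2,2-dimethyl-2H-chromen-6-yl)-8-(3-methylbut-2-en-1-yl)-2,3-dihydro-4H-chromen-4-one
Conditions: HCl (3 M aq), MeOH, 45 °C
Reagents that add atoms: none
Why: Acid-catalysed transacetalisation of both MOM ethers to methanol; the medium is non-basic, so C2 is not opened by retro-oxa-Michael, and the prenyl and chromene alkenes should tolerate dilute acid at this temperature.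

Compound list
1 | 5-bromo-4-fluoro-2-hydroxybenzaldehyde | O=Cc1cc(Br)c(F)cc1O | starting material
2 | 5-bromo-4-fluoro-2-(methoxymethoxy)benzaldehyde | COCOc1cc(F)c(Br)cc1C=O | intermediate
3 | trimethyl[(2-methylbut-3-yn-2-yl)oxy]silane | C#CC(C)(C)O[Si](C)(C)C | starting material
4 | (Z)-trimethyl{[2-methyl-4-(4,4,5,5-tetramethyl-1,3,2-dioxaborolan-2-yl)but-3-en-2-yl]oxy}silane | C[Si](C)(C)OC(C)(C)/C=C\B1OC(C)(C)C(C)(C)O1 | intermediate
5 | 4-fluoro-2-(methoxymethoxy)-5-[(Z)-3-methyl-3-(trimethylsilyloxy)but-1-en-1-yl]benzaldehyde (formed in the flask in step 3) | COCOc1cc(F)c(/C=C\C(C)(C)O[Si](C)(C)C)cc1C=O | intermediate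
6 | 4-fluoro-5-[(Z)-3-hydroxy-3-methylbut-1-en-1-yl]-2-(methoxymethoxy)benzaldehyde (formed in the flask in step 3 as its cesium alkoxide, drawn as the alcohol) | COCOc1cc(F)c(/C=C\C(C)(C)O)cc1C=O | intermediate
7 | 7-(methoxymethoxy)-2,2-dimethyl-2H-chromene-6-carbaldehyde | COCOc1cc2OC(C)(C)C=Cc2cc1C=O | intermediate
8 | 1-(2,4-dihydroxyphenyl)ethan-1-one | CC(=O)c1ccc(O)cc1O | starting material
9 | 1-bromo-3-methylbut-2-ene | CC(C)=CCBr | starting material
10 | 1-[2,4-dihydroxy-3-(3-methylbut-2-en-1-yl)phenyl]ethan-1-one | CC(=O)c1ccc(O)c(CC=C(C)C)c1O | intermediate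
11 | 1-[2-hydroxy-4-(methoxymethoxy)-3-(3-methylbut-2-en-1-yl)phenyl]ethan-1-one | CC(=O)c1ccc(OCOC)c(CC=C(C)C)c1O | intermediate
12 | (E)-1-[2-hydroxy-4-(methoxymethoxy)-3-(3-methylbut-2-en-1-yl)phenyl]-3-[7-(methoxymethoxy)-2,2-dimethyl-2H-chromen-6-yl]prop-2-en-1-one | COCOc1ccc(C(=O)/C=C/c2cc3C=CC(C)(C)Oc3cc2OCOC)c(O)c1CC=C(C)C | intermediate
13 | (2S)-7-(methoxymethoxy)-2-[7-(methoxymethoxy)-2,2-dimethyl-2H-chromen-6-yl]-8-(3-methylbut-2-en-1-yl)-2,3-dihydro-4H-chromen-4-one | CC(C)=CCc1c(OCOC)ccc2c1O[C@H](c1cc3c(cc1OCOC)OC(C)(C)C=C3)CC2=O | intermediate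
14 | (2S)-7-hydroxy-2-(7-hydroxy-2,2-dimethyl-2H-chromen-6-yl)-8-(3-methylbut-2-en-1-yl)-2,3-dihydro-4H-chromen-4-one | CC(C)=CCc1c(O)ccc2c1O[C@H](c1cc3c(cc1O)OC(C)(C)C=C3)CC2=O | target

Total step count: 8. Longest linear sequence: 5 steps (for example 1 → 2 → 7 → 12 → 13 → 14).

Steps most likely to fail

Step 7. The electron-rich ring B deactivates the enone, so the closure may stall near the chalcone/flavanone equilibrium, and reversible ring opening may erode the facial selectivity. The fallback sets out from 11 (with aldehyde 7) and comes back to the route at 13. Ketone 11 is C-acylated with diallyl carbonate (NaH, THF, reflux) to allyl 3-[2-hydroxy-4-(methoxymethoxy)-3-(3-methylbut-2-en-1-yl)phenyl]-3-oxopropanoate F1. Knoevenagel condensation of F1 with 7 (piperidinium acetate, toluene, molecular sieves) gives the alkylidene β-ketoester F2. The same thiourea should close this doubly activated acceptor irreversibly to the allyl (2S)-4-oxochromane-3-carboxylate F3. Deallylation and decarboxylation with Pd(PPh3)4 and morpholine in THF then give 13.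

Step 3. The Z geometry may be lost during transmetalation, the alkenylboronate may protodeboronate before coupling, or the alkoxide may be consumed before it reaches C4. The fallback sets out from 2 and comes back to the route at 7, passing through 6 as an isolated compound. Sonogashira coupling of 2 with 2-methylbut-3-yn-2-ol (Pd(PPh3)2Cl2, CuI, Et3N) gives 4-fluoro-5-(3-hydroxy-3-methylbut-1-yn-1-yl)-2-(methoxymethoxy)benzaldehyde F4. Semi-hydrogenation of F4 (H2, Pd/CaCO3 poisoned with Pb(OAc)2, quinoline) gives the (Z)-allylic alcohol 6. NaH in DMF then closes 6 to 7 by SNAr in a separate step.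

Step 4. O-alkylation, attack at C5 and double prenylation may compete with C-alkylation at C3. The fallback sets out from 8 and comes back to the route at 11. Iodination of 8 (I2, HIO3, aqueous EtOH) at the position between the two hydroxyl groups gives 1-(2,4-dihydroxy-3-iodophenyl)ethan-1-one F5. Selective protection of the 4-OH (MOMCl, K2CO3, acetone) gives 1-[2-hydroxy-3-iodo-4-(methoxymethoxy)phenyl]ethan-1-one F6. Stille coupling of F6 with tributyl(3-methylbut-2-en-1-yl)stannane (Pd(PPh3)4, DMF, 90 °C) then gives 11 with the prenyl group at a defined position.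

Further compounds
F1 | step 7 | allyl 3-[2-hydroxy-4-(methoxymethoxy)-3-(3-methylbut-2-en-1-yl)phenyl]-3-oxopropanoate | C=CCOC(=O)CC(=O)c1ccc(OCOC)c(CC=C(C)C)c1O
F2 | step 7 | allyl 2-[2-hydroxy-4-(methoxymethoxy)-3-(3-methylbut-2-en-1-yl)benzoyl]-3-[7-(methoxymethoxy)-2,2-dimethyl-2H-chromen-6-yl]prop-2-enoate | C=CCOC(=O)C(=Cc1cc2C=CC(C)(C)Oc2cc1OCOC)C(=O)c1ccc(OCOC)c(CC=C(C)C)c1O
F3 | step 7 | allyl (2S)-7-(methoxymethoxy)-2-[7-(methoxymethoxy)-2,2-dimethyl-2H-chromen-6-yl]-8-(3-methylbut-2-en-1-yl)-4-oxochromane-3-carboxylate | CC(C)=CCc1c(OCOC)ccc2c1O[C@H](c1cc3c(cc1OCOC)OC(C)(C)C=C3)C(C(=O)OCC=C)C2=O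
F4 | step 3 | 4-fluoro-5-(3-hydroxy-3-methylbut-1-yn-1-yl)-2-(methoxymethoxy)benzaldehyde | COCOc1cc(F)c(C#CC(C)(C)O)cc1C=O
F5 | step 4 | 1-(2,4-dihydroxy-3-iodophenyl)ethan-1-one | CC(=O)c1ccc(O)c(I)c1O
F6 | step 4 | 1-[2-hydroxy-3-iodo-4-(methoxymethoxy)phenyl]ethan-1-one | CC(=O)c1ccc(OCOC)c(I)c1O
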